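## Retrosynthetic overview

1. **Feature.** In dihydrofuran ring B, C2 is bonded to O1 and is benzylic to ring C, whose C4′ oxygen lies para to it. A cation at C2 therefore forms and re-forms easily. O1–C2 can be the last bond of ring B, and C2 can follow C3 (trans), so only C3 needs absolute control.
2. **Disconnections.** C5 (ring A)–C2″ (furan ring D) by Suzuki–Miyaura coupling. O1–C2 by acid-induced 5-exo closure of an ortho-hydroxyaryl 1,3-diol. C2–C3 by an Evans aldol of a ring A arylacetyl imide with O-benzylvanillin, where the acyl carbon becomes the C3 hydroxymethyl group.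
3. **Ring order.** Rings A, C and E (the benzo ring of the benzofuran) are bought. Ring B is closed in the bromide fragment and ring D in the eugenol fragment (5-endo-dig). The two halves are then joined.
4. **Protecting groups.** The ring A phenol is an allyl ether, freed without acid, so the triol is isolated before any ionisation; an acetal would need the ionising acid and would release formaldehyde beside a 1,3-diol. The ring C phenol is a benzyl ether and the side-chain alcohol a TBS ether.

Key step: step 8

Remark on the chemistry: locants O1, C2 and C3 follow the dihydrobenzofuran numbering of the target. The aldol adduct and the polyols made from it are drawn as the expected syn isomer. Any epimer at the carbinol carbon (later C2) is carried on unseparated, because the ring closure erases that centre.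

## Route

### Bromide fragment (steps 1–8)

Step 1
Reactants: 1 5-bromo-2-hydroxy-3-methoxybenzaldehyde
Product: 2 2-allyloxy-5-bromo-3-methoxybenzaldehyde
Conditions: allyl bromide, K2CO3, DMF, rt to 50 °C
Reagents that add atoms: allyl bromide, C=CCBr
Why: Williamson etherification of the acidic phenol proceeds by SN2 on allyl bromide, and the allyl ether withstands ylide, aqueous acid, chlorite, boron triflate and borohydride yet can later be removed without acid.

Step 2
Reactants: 2 2-allyloxy-5-bromo-3-methoxybenzaldehyde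
Product: 4 2-(2-allyloxy-5-bromo-3-methoxyphenyl)acetaldehyde, via methyl enol ether 3 (not isolated)
Conditions: MeOCH2PPh3Cl, KOt-Bu, THF, 0 °C to rt; then 3 M aq. HCl, THF, 50 °C
Reagents that add atoms: (methoxymethyl)triphenylphosphonium chloride, COC[P+](c1ccccc1)(c1ccccc1)c1ccccc1.[Cl-]; water, O
Why: Wittig methoxymethylenation followed by acid hydrolysis of the crude enol ether is the standard one-carbon homologation of an aryl aldehyde, and neither the aryl bromide nor the allyl aryl ether reacts with the ylide or with dilute HCl.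

Step 3
Reactants: 4 2-(2-allyloxy-5-bromo-3-methoxyphenyl)acetaldehyde
Product: 5 2-(2-allyloxy-5-bromo-3-methoxyphenyl)acetic acid
Conditions: NaClO2, NaH2PO4, 2-methyl-2-butene, t-BuOH/H2O, 0 °C to rt
Reagents that add atoms: sodium chlorite, [Na+].[O-]Cl=O
Why: The Pinnick oxidation converts the sensitive arylacetaldehyde into the acid under buffered conditions, while 2-methyl-2-butene takes up the hypochlorous acid that could otherwise chlorinate ring A or the allyl group.

Step 4
Reactants: 5 2-(2-allyloxy-5-bromo-3-methoxyphenyl)acetic acid; 6 (S)-4-benzyl-2-oxazolidinone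
Product: 8 (S)-3-[2-(2-allyloxy-5-bromo-3-methoxyphenyl)acetyl]-4-benzyloxazolidin-2-one, via mixed pivalic anhydride 7 (not isolated)
Conditions: PivCl, Et3N, THF, −20 °C; then 6, LiCl, −20 °C to rt
Reagents that add atoms: pivaloyl chloride, CC(C)(C)C(=O)Cl (its atoms stay in intermediate 7 only)
Why: N-acylation through the mixed pivalic anhydride under LiCl/Et3N needs no strong base, so ketene formation and self-condensation of the acidic arylacetyl unit are avoided, and attack occurs at the less hindered arylacetyl carbonyl.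

Step 5
Reactants: 8 (S)-3-[2-(2-allyloxy-5-bromo-3-methoxyphenyl)acetyl]-4-benzyloxazolidin-2-one; 9 4-benzyloxy-3-methoxybenzaldehyde
Product: 12 (S)-4-benzyl-3-[(2S,3S)-2-(2-allyloxy-5-bromo-3-methoxyphenyl)-3-(4-benzyloxy-3-methoxyphenyl)-3-hydroxypropanoyl]oxazolidin-2-one, via Z dibutylboron enolate 10 (not isolated), via dibutylboron aldolate 11 (not isolated)
Conditions: Bu2BOTf, Et3N, CH2Cl2, −78 to 0 °C; 9, −78 to 0 °C; pH 7 buffer, MeOH, 30 % H2O2, 0 °C
Reagents that add atoms: dibutylboron triflate, CCCCB(CCCC)OS(=O)(=O)C(F)(F)F (its atoms stay in intermediates 10 and 11 only)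
Why: Evans boron aldol, in which soft enolisation gives the Z enolate 10 that adds through a closed Zimmerman–Traxler chair with the auxiliary carbonyl turned away from the enolate oxygen, so that the C4 benzyl group of the S auxiliary blocks one enolate face and fixes the α-carbon (later C3) as 2S in the imide, which becomes the R descriptor of C3 once the acyl carbon is CH2OH; the carbinol centre should come out syn (3S) but has no bearing on the target.

Step 6
Reactants: 12 the syn aldol adduct
Product: 13 (1S,2R)-2-(2-allyloxy-5-bromo-3-methoxyphenyl)-1-(4-benzyloxy-3-methoxyphenyl)propane-1,3-diol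
Conditions: LiBH4, THF/MeOH (20:1), 0 °C
Reagents that add atoms: none
Why: Reductive auxiliary cleavage, in which LiBH4 attacks the more electrophilic exocyclic imide carbonyl and takes it to the primary alcohol, the low temperature and weakly basic medium restraining retro-aldol cleavage and epimerisation of the α-aryl centre, while aryl bromide, allyl ether and benzyl ether are inert.

Step 7
Reactants: 13 (1S,2R)-2-(2-allyloxy-5-bromo-3-methoxyphenyl)-1-(4-benzyloxy-3-methoxyphenyl)propane-1,3-diol
Product: 14 (1S,2R)-2-(5-bromo-2-hydroxy-3-methoxyphenyl)-1-(4-benzyloxy-3-methoxyphenyl)propane-1,3-diol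
Conditions: Pd(PPh3)4 (5 mol %), morpholine, THF, rt
Reagents that add atoms: none
Why: Tsuji–Trost-type deallylation, in which zerovalent palladium ionises the allyl aryl ether at room temperature and morpholine traps the π-allyl complex, whereas oxidative addition into the electron-rich C–Br bond needs heating, so the phenol is freed under neutral conditions that leave the acid-sensitive benzylic alcohol untouched.

Step 8
Reactants: 14 (1S,2R)-2-(5-bromo-2-hydroxy-3-methoxyphenyl)-1-(4-benzyloxy-3-methoxyphenyl)propane-1,3-diol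
Product: 16 [(2S,3R)-2-(4-benzyloxy-3-methoxyphenyl)-5-bromo-7-methoxy-2,3-dihydrobenzofuran-3-yl]methanol, via para-benzyloxybenzylic cation 15 (not isolated)
Conditions: p-TsOH·H2O (10 mol %), CH2Cl2 (0.02 M), 0 °C to rt
Reagents that add atoms: none
Why: Protonation of the C2 hydroxyl and loss of water give the planar cation 15, which the para benzyloxy oxygen of ring C stabilises as a quinone-methide-like oxocarbenium ion, so either C2 epimer of the triol funnels into one intermediate while the unassisted primary hydroxyl stays. The nearest established reaction is the acid-induced ring closure of ortho-hydroxyaryl-substituted 1-arylpropane-1,3-diols used to make phenylcoumaran (β-5) lignin models. Ring B closes by 5-exo-trig attack of the ring A phenol oxygen on C2 (bond O1–C2), the C2=C1′ bond of the quinoid form lying outside the new ring. The new stereocentre C2 is governed by C3: the aryl group takes the ring face opposite to the C3 hydroxymethyl group, and because the para-alkoxybenzylic O1–C2 bond can re-ionise under the same acid, any cis isomer should drain to the more stable trans (2S,3R) isomer. The step needs chemoselectivity for the phenol over the primary alcohol and over intermolecular capture, which is secured by the strain of the alternative 4-exo oxetane closure, by the reversibility of every O-capture and by dilution. C3 carries no acidifying group, and catalytic acid at low temperature should keep proton loss from C3 and formaldehyde loss from the cation slow relative to ring closure.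

### Boronate fragment (steps 9–14)

Step 9
Reactants: 17 eugenol (4-allyl-2-methoxyphenol)
Product: 19 4-(3-hydroxypropyl)-2-methoxyphenol (dihydroconiferyl alcohol), via bis-boryl adduct 18 (not isolated)
Conditions: 9-BBN (2.2 equiv), THF, 0 °C to rt; then NaOH, 30 % H2O2, 0 °C
Reagents that add atoms: hydrogen peroxide, OO; 9-BBN, [H]B1C2CCCC1CCC2 (its atoms stay in intermediate 18 only)
Why: Hydroboration–oxidation with bulky 9-BBN places boron on the terminal carbon of the allyl group (anti-Markovnikov), one further equivalent being consumed by the phenol as a borinate that is cleaved again in the alkaline peroxide work-up.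

Step 10
Reactants: 19 4-(3-hydroxypropyl)-2-methoxyphenol
Product: 20 4-(3-hydroxypropyl)-2-iodo-6-methoxyphenol
Conditions: NaI, aq. NaOCl, NaOH, MeOH, 0 °C; Na2S2O3, dilute HCl work-up
Reagents that add atoms: sodium iodide, [Na+].[I-]
Why: Electrophilic aromatic iodination of the phenoxide by hypoiodite made in the flask goes ortho to the phenoxide oxygen, because the para position carries the side chain and the other ortho position the methoxy group.

Step 11
Reactants: 20 4-(3-hydroxypropyl)-2-iodo-6-methoxyphenol; 21 trimethylsilylacetylene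
Product: 22 4-(3-hydroxypropyl)-2-methoxy-6-[(trimethylsilyl)ethynyl]phenol
Conditions: PdCl2(PPh3)2 (3 mol %), CuI (5 mol %), Et3N, THF, rt to 40 °C
Reagents that add atoms: none
Why: Sonogashira coupling of an aryl iodide with a terminal alkyne runs near room temperature and tolerates the free phenol and alcohol.

Step 12
Reactants: 22 4-(3-hydroxypropyl)-2-methoxy-6-[(trimethylsilyl)ethynyl]phenol
Product: 24 3-(7-methoxybenzofuran-5-yl)propan-1-ol, via 2-ethynylphenol 23 (not isolated)
Conditions: TBAF, THF, 65 °C
Reagents that add atoms: none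
Why: Fluoride removes the alkynyl silyl group and the basic medium then drives the 5-endo-dig addition of the phenoxide to the alkyne (cycloisomerisation of an ortho-alkynylphenol), which closes furan ring D, and any 2-silylbenzofuran from early cyclisation is protodesilylated under the same conditions.

Step 13
Reactants: 24 3-(7-methoxybenzofuran-5-yl)propan-1-ol
Product: 25 tert-butyl[3-(7-methoxybenzofuran-5-yl)propoxy]dimethylsilane
Conditions: TBSCl, imidazole, DMF, rt
Reagents that add atoms: tert-butyldimethylsilyl chloride, CC(C)(C)[Si](C)(C)Cl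
Why: Standard silylation of the only remaining hydroxyl group removes the acidic proton before the lithiation.

Step 14
Reactants: 25 tert-butyl[3-(7-methoxybenzofuran-5-yl)propoxy]dimethylsilane
Product: 28 tert-butyl{3-[7-methoxy-2-(4,4,5,5-tetramethyl-1,3,2-dioxaborolan-2-yl)benzofuran-5-yl]propoxy}dimethylsilane, via 2-lithiobenzofuran 26 (not isolated), via lithium borate complex 27 (not isolated)
Conditions: n-BuLi, THF, −78 °C; i-PrOBpin, −78 °C to rt; aq. NH4Cl
Reagents that add atoms: 2-isopropoxy-4,4,5,5-tetramethyl-1,3,2-dioxaborolane, CC(C)OB1OC(C)(C)C(C)(C)O1; n-butyllithium, [Li]CCCC (lithium stays in intermediates 26 and 27 only)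
Why: Lithiation–borylation, in which the C2–H next to the furan oxygen is the most acidic position of a benzofuran, so n-BuLi at −78 °C metalates there and the aryllithium is trapped by the isopropoxyboronate, which loses isopropoxide on work-up.

### Union and deprotection (steps 15–17)

Step 15
Reactants: 16 [(2S,3R)-2-(4-benzyloxy-3-methoxyphenyl)-5-bromo-7-methoxy-2,3-dihydrobenzofuran-3-yl]methanol; 28 the benzofuran-2-yl pinacol boronate
Product: 29 [(2S,3R)-2-(4-benzyloxy-3-methoxyphenyl)-5-{5-[3-(tert-butyldimethylsilyloxy)propyl]-7-methoxybenzofuran-2-yl}-7-methoxy-2,3-dihydrobenzofuran-3-yl]methanol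
Conditions: Pd(OAc)2 (3 mol %), SPhos (6 mol %), K3PO4, THF/H2O, 50 °C
Reagents that add atoms: none
Why: Suzuki–Miyaura coupling, in which the electron-rich bulky phosphine speeds oxidative addition into the electron-rich C5–Br bond so that coupling at moderate temperature can outpace protodeboronation of the 2-benzofuranyl boronate, while the free alcohol, the ethers and both stereocentres (no acidic C–H, para oxygen capped) are unaffected by aqueous K3PO4.

Step 16
Reactants: 29 the silylated coupling product
Product: 30 3-{2-[(2S,3R)-2-(4-benzyloxy-3-methoxyphenyl)-3-(hydroxymethyl)-7-methoxy-2,3-dihydrobenzofuran-5-yl]-7-methoxybenzofuran-5-yl}propan-1-ol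
Conditions: TBAF, THF, 0 °C to rt
Reagents that add atoms: none
Why: Fluoride cleaves the primary TBS ether through formation of the strong Si–F bond, and nothing else in the molecule responds to TBAF.

Step 17
Reactants: 30 the O-benzyl ether of the target
Product: 31 CNP0308311.1, 4-{(2S,3R)-3-(hydroxymethyl)-5-[5-(3-hydroxypropyl)-7-methoxybenzofuran-2-yl]-7-methoxy-2,3-dihydrobenzofuran-2-yl}-2-methoxyphenol
Conditions: H2 (1 atm), 10 % Pd/C, EtOAc/EtOH, rt, stopped at full conversion
Reagents that add atoms: none
Why: Catalytic hydrogenolysis of the aryl benzyl ether is much faster than hydrogenolysis of the cyclic O1–C2 benzylic ether or saturation of the 2-arylbenzofuran, so in a neutral solvent at 1 atm it should free the phenol with C2 and C3 untouched.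

## Compound list

1 | 5-bromo-2-hydroxy-3-methoxybenzaldehyde | O=Cc1cc(Br)cc(OC)c1O | starting material
2 | 2-allyloxy-5-bromo-3-methoxybenzaldehyde | O=Cc1cc(Br)cc(OC)c1OCC=C | intermediate
3 | 2-allyloxy-5-bromo-1-methoxy-3-(2-methoxyvinyl)benzene (E/Z) | COC=Cc1cc(Br)cc(OC)c1OCC=C | intermediate (not isolated)
4 | 2-(2-allyloxy-5-bromo-3-methoxyphenyl)acetaldehyde | O=CCc1cc(Br)cc(OC)c1OCC=C | intermediate
5 | 2-(2-allyloxy-5-bromo-3-methoxyphenyl)acetic acid | OC(=O)Cc1cc(Br)cc(OC)c1OCC=C | intermediate
6 | (S)-4-benzyl-2-oxazolidinone | O=C1OC[C@H](Cc2ccccc2)N1 | starting material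
7 | 2-(2-allyloxy-5-bromo-3-methoxyphenyl)acetic pivalic anhydride | CC(C)(C)C(=O)OC(=O)Cc1cc(Br)cc(OC)c1OCC=C | intermediate (not isolated)
8 | (S)-3-[2-(2-allyloxy-5-bromo-3-methoxyphenyl)acetyl]-4-benzyloxazolidin-2-one | O=C1OC[C@H](Cc2ccccc2)N1C(=O)Cc1cc(Br)cc(OC)c1OCC=C | intermediate
9 | 4-benzyloxy-3-methoxybenzaldehyde | COc1cc(C=O)ccc1OCc1ccccc1 | starting material
10 | Z dibutylboron enolate of 8 | O=C1OC[C@H](Cc2ccccc2)N1/C(OB(CCCC)CCCC)=C/c1cc(Br)cc(OC)c1OCC=C | intermediate (not isolated)
11 | dibutylboron aldolate of 12 | O=C1OC[C@H](Cc2ccccc2)N1C(=O)[C@@H](c1cc(Br)cc(OC)c1OCC=C)[C@H](OB(CCCC)CCCC)c1ccc(OCc2ccccc2)c(OC)c1 | intermediate (not isolated)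
12 | (4S,2′S,3′S) syn aldol adduct | O=C1OC[C@H](Cc2ccccc2)N1C(=O)[C@@H](c1cc(Br)cc(OC)c1OCC=C)[C@H](O)c1ccc(OCc2ccccc2)c(OC)c1 | intermediate
13 | (1S,2R)-2-(2-allyloxy-5-bromo-3-methoxyphenyl)-1-(4-benzyloxy-3-methoxyphenyl)propane-1,3-diol | OC[C@@H](c1cc(Br)cc(OC)c1OCC=C)[C@H](O)c1ccc(OCc2ccccc2)c(OC)c1 | intermediate
14 | (1S,2R)-2-(5-bromo-2-hydroxy-3-methoxyphenyl)-1-(4-benzyloxy-3-methoxyphenyl)propane-1,3-diol (key-step precursor) | OC[C@@H](c1cc(Br)cc(OC)c1O)[C@H](O)c1ccc(OCc2ccccc2)c(OC)c1 | intermediate
15 | para-benzyloxybenzylic cation, C3 configured R | COc1cc([CH+][C@@H](CO)c2cc(Br)cc(OC)c2O)ccc1OCc1ccccc1 | intermediate (not isolated)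
16 | [(2S,3R)-2-(4-benzyloxy-3-methoxyphenyl)-5-bromo-7-methoxy-2,3-dihydrobenzofuran-3-yl]methanol (key-step product) | COc1cc([C@H]2Oc3c(OC)cc(Br)cc3[C@@H]2CO)ccc1OCc1ccccc1 | intermediate
17 | eugenol | C=CCc1ccc(O)c(OC)c1 | starting material
18 | O,C-bis(9-borabicyclo[3.3.1]nonan-9-yl) adduct of eugenol | COc1cc(CCCB2C3CCCC2CCC3)ccc1OB1C2CCCC1CCC2 | intermediate (not isolated)
19 | 4-(3-hydroxypropyl)-2-methoxyphenol | COc1cc(CCCO)ccc1O | intermediate
20 | 4-(3-hydroxypropyl)-2-iodo-6-methoxyphenol | COc1cc(CCCO)cc(I)c1O | intermediate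
21 | trimethylsilylacetylene | C#C[Si](C)(C)C | starting material
22 | 4-(3-hydroxypropyl)-2-methoxy-6-[(trimethylsilyl)ethynyl]phenol | COc1cc(CCCO)cc(C#C[Si](C)(C)C)c1O | intermediate
23 | 2-ethynyl-4-(3-hydroxypropyl)-6-methoxyphenol | COc1cc(CCCO)cc(C#C)c1O | intermediate (not isolated)
24 | 3-(7-methoxybenzofuran-5-yl)propan-1-ol | COc1cc(CCCO)cc2ccoc12 | intermediate
25 | tert-butyl[3-(7-methoxybenzofuran-5-yl)propoxy]dimethylsilane | COc1cc(CCCO[Si](C)(C)C(C)(C)C)cc2ccoc12 | intermediate
26 | 2-lithio derivative of 25 | COc1cc(CCCO[Si](C)(C)C(C)(C)C)cc2cc([Li])oc12 | intermediate (not isolated)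
27 | lithium (benzofuran-2-yl)(isopropoxy)pinacolatoborate | [Li+].COc1cc(CCCO[Si](C)(C)C(C)(C)C)cc2cc(oc12)[B-]1(OC(C)C)OC(C)(C)C(C)(C)O1 | intermediate (not isolated)
28 | benzofuran-2-yl pinacol boronate | COc1cc(CCCO[Si](C)(C)C(C)(C)C)cc2cc(B3OC(C)(C)C(C)(C)O3)oc12 | intermediate
29 | (2S,3R) coupling product, TBS and benzyl protected | COc1cc([C@H]2Oc3c(OC)cc(-c4cc5cc(CCCO[Si](C)(C)C(C)(C)C)cc(OC)c5o4)cc3[C@@H]2CO)ccc1OCc1ccccc1 | intermediate
30 | (2S,3R) O-benzyl ether of the target | COc1cc([C@H]2Oc3c(OC)cc(-c4cc5cc(CCCO)cc(OC)c5o4)cc3[C@@H]2CO)ccc1OCc1ccccc1 | intermediate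
31 | CNP0308311.1, (2S,3R) | COc1cc([C@H]2Oc3c(OC)cc(-c4cc5cc(CCCO)cc(OC)c5o4)cc3[C@@H]2CO)ccc1O | target

## Step count and risks

Total step count: 17.
Longest linear sequence: 11 steps (steps 1–8 and 15–17, from 1). The boronate branch (steps 9–14) adds 6 steps.

### Steps most likely to fail

**1. Step 8.**
- *Risk.* The cation may fragment with loss of formaldehyde from the free C3 hydroxymethyl group. It may lose the C3 proton, which would erode the C3 configuration on re-protonation. It may also alkylate another electron-rich ring before the phenol closes.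
- *Fallback, from 13 back to 16.* The hydroxymethyl oxygen is masked before ionisation, so the fragmentation channel is closed structurally and the larger C3 substituent reinforces the trans preference.
- Selective silylation of the primary hydroxyl of 13 (TBDPSCl, imidazole, CH2Cl2) should give the primary tert-butyldiphenylsilyl ether F1.
- Deallylation as in step 7 gives the silylated phenol F2.
- Acid closure, now possible in CH2Cl2 at low temperature, gives the silylated trans-dihydrobenzofuran F3.
- TBAF in THF returns 16.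

**2. Step 5.**
- *Risk.* Addition to the electron-rich aldehyde may be slow and the boron aldolate may revert. The ortho-substituted aryl group on the enolate may lower facial control. The acidic α-aryl centre may epimerise in the work-up.
- *Fallback, from 8 back to 13.* C3 is set by forming its bond to the hydroxymethyl carbon under auxiliary control, and the C2–aryl bond is made without control, which the later ring closure tolerates.
- The titanium enolate of 8 (TiCl4, i-Pr2NEt, CH2Cl2, 0 °C) is hydroxymethylated with 1,3,5-trioxane/TiCl4 to the (R)-3-hydroxy-2-arylpropanoyl imide F4. The chelated enolate reacts with the facial sense opposite to the boron aldol. The acyl carbon now becomes C2 and the new carbon the hydroxymethyl group, so the same S auxiliary serves.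
- TBSCl/imidazole gives the silyl ether F5, and LiBH4 gives the (S)-mono-silylated diol F6.
- Dess–Martin periodinane gives the (R)-α-aryl aldehyde F7, which is used crude and cold because this centre is configurationally labile.
- (4-Benzyloxy-3-methoxyphenyl)magnesium bromide F8 (from 1-benzyloxy-4-bromo-2-methoxybenzene and Mg) is added at −78 °C to give the silylated carbinol F9 as both carbinol epimers.
- TBAF gives 13 together with its (1R,2R) epimer F10.
- Both pass through step 7 (F10 giving the epimeric triol F11), and both triols deliver the same cation 15 in step 8.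

**3. Step 15.**
- *Risk.* Protodeboronation of the 2-benzofuranyl boronate may outrun the slow oxidative addition into the electron-rich C5–Br bond.
- *Fallback, from 16 and 20 back to 30.* Furan ring D is built on the dihydrobenzofuran instead of being coupled preformed.
- Sonogashira coupling of 16 with 21 (PdCl2(PPh3)2, CuI, Et3N, DMF, 80 °C) gives the silylalkyne F12.
- K2CO3/MeOH gives the terminal alkyne F13.
- A second Sonogashira coupling with iodophenol 20 (PdCl2(PPh3)2, CuI, Et3N, DMF, 70 °C) gives the ortho-alkynylphenol F14.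
- F14 should cyclise 5-endo-dig in the same flask to 30, so steps 11–16 are not needed.

## Further compounds

F1 | step 8 | (1S,2R)-2-(2-allyloxy-5-bromo-3-methoxyphenyl)-1-(4-benzyloxy-3-methoxyphenyl)-3-(tert-butyldiphenylsilyloxy)propan-1-ol | CC(C)(C)[Si](c1ccccc1)(c1ccccc1)OC[C@@H](c1cc(Br)cc(OC)c1OCC=C)[C@H](O)c1ccc(OCc2ccccc2)c(OC)c1
F2 | step 8 | 4-bromo-2-[(1S,2R)-1-(4-benzyloxy-3-methoxyphenyl)-3-(tert-butyldiphenylsilyloxy)-1-hydroxypropan-2-yl]-6-methoxyphenol | CC(C)(C)[Si](c1ccccc1)(c1ccccc1)OC[C@@H](c1cc(Br)cc(OC)c1O)[C@H](O)c1ccc(OCc2ccccc2)c(OC)c1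
F3 | step 8 | tert-butyldiphenylsilyl ether of 16, (2S,3R) | COc1cc([C@H]2Oc3c(OC)cc(Br)cc3[C@@H]2CO[Si](c2ccccc2)(c2ccccc2)C(C)(C)C)ccc1OCc1ccccc1
F4 | step 5 | (S)-3-[(R)-2-(2-allyloxy-5-bromo-3-methoxyphenyl)-3-hydroxypropanoyl]-4-benzyloxazolidin-2-one | O=C1OC[C@H](Cc2ccccc2)N1C(=O)[C@H](c1cc(Br)cc(OC)c1OCC=C)CO
F5 | step 5 | tert-butyldimethylsilyl ether of F4 | O=C1OC[C@H](Cc2ccccc2)N1C(=O)[C@H](c1cc(Br)cc(OC)c1OCC=C)CO[Si](C)(C)C(C)(C)C
F6 | step 5 | (S)-2-(2-allyloxy-5-bromo-3-methoxyphenyl)-3-(tert-butyldimethylsilyloxy)propan-1-ol | OC[C@H](c1cc(Br)cc(OC)c1OCC=C)CO[Si](C)(C)C(C)(C)C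
F7 | step 5 | (R)-2-(2-allyloxy-5-bromo-3-methoxyphenyl)-3-(tert-butyldimethylsilyloxy)propanal | O=C[C@H](c1cc(Br)cc(OC)c1OCC=C)CO[Si](C)(C)C(C)(C)C
F8 | step 5 | (4-benzyloxy-3-methoxyphenyl)magnesium bromide | COc1cc([Mg]Br)ccc1OCc1ccccc1
F9 | step 5 | (2R)-2-(2-allyloxy-5-bromo-3-methoxyphenyl)-1-(4-benzyloxy-3-methoxyphenyl)-3-(tert-butyldimethylsilyloxy)propan-1-ol, both C1 epimers | OC(c1ccc(OCc2ccccc2)c(OC)c1)[C@H](c1cc(Br)cc(OC)c1OCC=C)CO[Si](C)(C)C(C)(C)C
F10 | step 5 | (1R,2R) epimer of 13 | OC[C@@H](c1cc(Br)cc(OC)c1OCC=C)[C@@H](O)c1ccc(OCc2ccccc2)c(OC)c1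
F11 | step 5 | (1R,2R) epimer of 14 | OC[C@@H](c1cc(Br)cc(OC)c1O)[C@@H](O)c1ccc(OCc2ccccc2)c(OC)c1
F12 | step 15 | [(2S,3R)-2-(4-benzyloxy-3-methoxyphenyl)-7-methoxy-5-[(trimethylsilyl)ethynyl]-2,3-dihydrobenzofuran-3-yl]methanol | COc1cc([C@H]2Oc3c(OC)cc(C#C[Si](C)(C)C)cc3[C@@H]2CO)ccc1OCc1ccccc1
F13 | step 15 | [(2S,3R)-2-(4-benzyloxy-3-methoxyphenyl)-5-ethynyl-7-methoxy-2,3-dihydrobenzofuran-3-yl]methanol | COc1cc([C@H]2Oc3c(OC)cc(C#C)cc3[C@@H]2CO)ccc1OCc1ccccc1
F14 | step 15 | ortho-alkynylphenol from F13 and 20, (2S,3R) | COc1cc([C@H]2Oc3c(OC)cc(C#Cc4cc(CCCO)cc(OC)c4O)cc3[C@@H]2CO)ccc1OCc1ccccc1
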